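**Plan**
- Retrosynthesis: the 4,5-epoxide oxygen, the C8 methacrylate and the C13 acetate are removed first. Then C6–C7, C11–C12 and C12–O are cut together (C6 enal + C7≡C11 alkyne + CO). The open chain is cut at C1–C2 (Weinreb amide + alkyllithium) and at C7–C8 (acid chloride + terminal alkyne).
- Enabling feature: the butenolide (O–C6, C7=C11, C12=O) is the formal [2+2+1] adduct of the C6 aldehyde, the C13-bearing C7≡C11 alkyne and CO. Its C6–C7 bond is also a bond of the ten-membered carbocycle (C1–C10), so one cyclocarbonylation can close both rings.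
- Forward: the citramalate C8–C10/C1 unit is taken to an ynone, a propargylic carbinol and a Weinreb amide. The C2–C6 iodide is joined at C1, and the acyclic ynal is closed to carbocycle and lactone in one operation. Desilylation, two acylations and epoxidation finish the synthesis.
- Stereochemistry: C10 from (R)-citramalic acid; C8 by catalyst-controlled transfer hydrogenation; 4E geometry by syn-carboalumination; C6 in the ring closure under control of C8; C4/C5 by peracid on the outer face of the E-alkene.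

Key step: step 14

Assumption: atoms are numbered as in germacranolides (C1 ketone, C4–C5 epoxide, C6 lactone carbinol, C7=C11, C8 ester carbinol, C10 acetoxy carbon, C12 lactone carbonyl, C13 acetoxymethyl); silyl ethers 3 and 9 are bought, each being one silylation away from propargyl alcohol or 3-butyn-1-ol.

**Route**

Step 1
Reactants: 1 (R)-citramalic acid
Product: 2 2-[(4R)-2,2,4-trimethyl-5-oxo-1,3-dioxolan-4-yl]acetic acid
Conditions: 2,2-dimethoxypropane, p-TsOH (cat.), 23 °C
Reagents that add atoms: 2,2-dimethoxypropane, COC(C)(C)OC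
Why: Acid-catalysed 1,3-dioxolan-4-one (acetonide) formation engages only the α-hydroxy acid, as in the malic acid series, so the two carboxyl groups are differentiated and the tertiary hydroxyl is masked without touching C10.

Step 2
Reactants: 2 2-[(4R)-2,2,4-trimethyl-5-oxo-1,3-dioxolan-4-yl]acetic acid; 3 tert-butyldimethyl(prop-2-yn-1-yloxy)silane
Product: 5 (5R)-5-{5-[(tert-butyldimethylsilyl)oxy]-2-oxopent-3-yn-1-yl}-2,2,5-trimethyl-1,3-dioxolan-4-one, via acid chloride 4 (not isolated)
Conditions: (COCl)2, DMF (cat.), CH2Cl2, 0 → 23 °C; evaporate; 3, PdCl2(PPh3)2 (2 mol%), CuI (4 mol%), Et3N, THF, 23 °C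
Reagents that add atoms: none
Why: Acyl Sonogashira coupling of the acid chloride with the terminal alkyne forms the C7–C8 bond as an ynone under mild amine conditions that the dioxolanone and the silyl ether tolerate.

Step 3
Reactants: 5 (5R)-5-{5-[(tert-butyldimethylsilyl)oxy]-2-oxopent-3-yn-1-yl}-2,2,5-trimethyl-1,3-dioxolan-4-one
Product: 6 (5R)-5-{(2S)-5-[(tert-butyldimethylsilyl)oxy]-2-hydroxypent-3-yn-1-yl}-2,2,5-trimethyl-1,3-dioxolan-4-one
Conditions: Ru[(S,S)-TsDPEN](p-cymene) (2 mol%), i-PrOH, 23 °C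
Reagents that add atoms: none
Why: Noyori asymmetric transfer hydrogenation of an alkynyl ketone is catalyst-controlled, and the (S,S)-catalyst, with the alkynyl group as the π-substituent, should deliver hydride to the face that gives the (S)-carbinol at C8 under neutral conditions.

Step 4
Reactants: 6 (5R)-5-{(2S)-5-[(tert-butyldimethylsilyl)oxy]-2-hydroxypent-3-yn-1-yl}-2,2,5-trimethyl-1,3-dioxolan-4-one
Product: 7 (5R)-5-{(2S)-2,5-bis[(tert-butyldimethylsilyl)oxy]pent-3-yn-1-yl}-2,2,5-trimethyl-1,3-dioxolan-4-one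
Conditions: TBSCl, imidazole, DMF, 23 °C (crude 6 used at once)
Reagents that add atoms: tert-butyldimethylsilyl chloride, CC(C)(C)[Si](C)(C)Cl
Why: Routine silylation of the secondary propargylic alcohol blocks C8–OH before it can translactonise onto the dioxolanone carbonyl.

Step 5
Reactants: 7 (5R)-5-{(2S)-2,5-bis[(tert-butyldimethylsilyl)oxy]pent-3-yn-1-yl}-2,2,5-trimethyl-1,3-dioxolan-4-one
Product: 8 (2R,4S)-4,7-bis[(tert-butyldimethylsilyl)oxy]-2-hydroxy-N-methoxy-N,2-dimethylhept-5-ynamide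
Conditions: MeNH(OMe)·HCl, i-PrMgCl, THF, −20 → 0 °C
Reagents that add atoms: N,O-dimethylhydroxylamine hydrochloride, CNOC.Cl
Why: Weinreb aminolysis of the activated dioxolanone by the magnesium amide opens the acylal with loss of acetone and gives the C1 Weinreb amide with the C10 hydroxyl free.

Step 6
Reactants: 9 tert-butyl(but-3-yn-1-yloxy)dimethylsilane
Product: 12 (E)-5-[(tert-butyldimethylsilyl)oxy]-3-methylpent-2-en-1-ol, via alkenyldimethylalane 10 (not isolated), via lithium alkenylalanate 11 (not isolated)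
Conditions: Me3Al, Cp2ZrCl2 (25 mol%), CH2Cl2, 0 → 23 °C; evaporate; n-BuLi, THF–hexane, −78 °C; (CH2O)n, → 23 °C; aq. Rochelle salt
Reagents that add atoms: trimethylaluminium, C[Al](C)C; formaldehyde (as paraformaldehyde), C=O
Why: Negishi zirconium-catalysed carboalumination adds methyl and aluminium syn across the terminal alkyne (methyl to the internal carbon), and hydroxymethylation of the alanate proceeds with retention, which fixes the 4E geometry and installs C6.

Step 7
Reactants: 12 (E)-5-[(tert-butyldimethylsilyl)oxy]-3-methylpent-2-en-1-ol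
Product: 13 tert-butyl{[(E)-5-[(4-methoxybenzyl)oxy]-3-methylpent-3-en-1-yl]oxy}dimethylsilane
Conditions: NaH, PMBCl, Bu4NI (cat.), THF–DMF, 0 → 23 °C
Reagents that add atoms: 4-methoxybenzyl chloride, COc1ccc(CCl)cc1
Why: Williamson etherification protects the allylic C6 hydroxyl with a group that survives fluoride and organolithium reagents and is later removed oxidatively.

Step 8
Reactants: 13 tert-butyl{[(E)-5-[(4-methoxybenzyl)oxy]-3-methylpent-3-en-1-yl]oxy}dimethylsilane
Product: 14 (E)-5-[(4-methoxybenzyl)oxy]-3-methylpent-3-en-1-ol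
Conditions: TBAF, THF, 0 → 23 °C
Reagents that add atoms: none
Why: Fluoride-mediated desilylation frees the homoallylic C2 hydroxyl and leaves the PMB ether untouched.

Step 9
Reactants: 14 (E)-5-[(4-methoxybenzyl)oxy]-3-methylpent-3-en-1-ol
Product: 15 1-({[(E)-5-iodo-3-methylpent-2-en-1-yl]oxy}methyl)-4-methoxybenzene
Conditions: I2, PPh3, imidazole, CH2Cl2, 0 °C
Reagents that add atoms: iodine, II
Why: Appel-type iodination (PPh3/I2/imidazole) converts the primary alcohol into the iodide by SN2 displacement without affecting the trisubstituted alkene.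

Step 10
Reactants: 15 1-({[(E)-5-iodo-3-methylpent-2-en-1-yl]oxy}methyl)-4-methoxybenzene; 8 (2R,4S)-4,7-bis[(tert-butyldimethylsilyl)oxy]-2-hydroxy-N-methoxy-N,2-dimethylhept-5-ynamide
Product: 17 (2E,7R,9S)-9,12-bis[(tert-butyldimethylsilyl)oxy]-7-hydroxy-1-[(4-methoxybenzyl)oxy]-3,7-dimethyldodec-2-en-10-yn-6-one, via alkyllithium 16 (not isolated)
Conditions: 15 (1.5 equiv), t-BuLi (2 equiv per iodide), Et2O, −78 °C; add to 8 pretreated with i-PrMgCl (1.0 equiv), THF, −78 → −20 °C; aq. NH4Cl
Reagents that add atoms: none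
Why: Iodine–lithium exchange gives the primary alkyllithium at −78 °C, and its addition to the Weinreb amide (tertiary hydroxyl held as the magnesium alkoxide) stops at the chelated tetrahedral intermediate, so the Weinreb ketone synthesis forms the C1–C2 bond without over-addition.

Step 11
Reactants: 17 (2E,7R,9S)-9,12-bis[(tert-butyldimethylsilyl)oxy]-7-hydroxy-1-[(4-methoxybenzyl)oxy]-3,7-dimethyldodec-2-en-10-yn-6-one
Product: 18 (2E,7R,9S)-9,12-bis[(tert-butyldimethylsilyl)oxy]-1-[(4-methoxybenzyl)oxy]-3,7-dimethyl-6-oxododec-2-en-10-yn-7-yl acetate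
Conditions: Ac2O, DMAP, Et3N, CH2Cl2, 23 → 40 °C
Reagents that add atoms: acetic anhydride, CC(=O)OC(C)=O
Why: DMAP-catalysed (Steglich-type) acylation is the standard way to acetylate a hindered tertiary alcohol and installs the C10 acetate now that no organometallic step remains.

Step 12
Reactants: 18 (2E,7R,9S)-9,12-bis[(tert-butyldimethylsilyl)oxy]-1-[(4-methoxybenzyl)oxy]-3,7-dimethyl-6-oxododec-2-en-10-yn-7-yl acetate
Product: 19 (2E,7R,9S)-9,12-bis[(tert-butyldimethylsilyl)oxy]-1-hydroxy-3,7-dimethyl-6-oxododec-2-en-10-yn-7-yl acetate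
Conditions: DDQ, CH2Cl2–pH 7 buffer, 0 °C
Reagents that add atoms: none
Why: Oxidative cleavage of the PMB ether with DDQ frees the allylic C6 hydroxyl while silyl ethers, acetate, ketone and alkyne are inert.

Step 13
Reactants: 19 (2E,7R,9S)-9,12-bis[(tert-butyldimethylsilyl)oxy]-1-hydroxy-3,7-dimethyl-6-oxododec-2-en-10-yn-7-yl acetate
Product: 20 (2E,7R,9S)-9,12-bis[(tert-butyldimethylsilyl)oxy]-3,7-dimethyl-1,6-dioxododec-2-en-10-yn-7-yl acetate
Conditions: activated MnO2, CH2Cl2, 23 °C; filter and use at once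
Reagents that add atoms: none
Why: Manganese dioxide oxidises only the allylic alcohol and, being neutral and heterogeneous, gives the β,β-disubstituted enal without E/Z isomerisation.

Step 14
Reactants: 20 (2E,7R,9S)-9,12-bis[(tert-butyldimethylsilyl)oxy]-3,7-dimethyl-1,6-dioxododec-2-en-10-yn-7-yl acetate
Product: 23 (6R,8S,10R)-10-acetoxy-8,13-bis[(tert-butyldimethylsilyl)oxy]-1-oxogermacra-4E,7(11)-dien-12,6-olide, via oxanickelacyclopentene 21 (not isolated), via acylnickel alkoxide 22 (not isolated)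
Conditions: Ni(cod)2 (1.2 equiv), PCy3 (1.2 equiv), toluene, 23 °C, slow addition of 20 (final 2 mM); then CO (1 atm), 23 °C
Reagents that add atoms: carbon monoxide, [C-]#[O+]
Why: Proposed new method: nickel(0)–PCy3 couples the C6 aldehyde C=O and the C7≡C11 alkyne oxidatively to oxanickelacyclopentene 21 (C6–C7 bond), CO inserts into the Ni–C11 bond to give acyl 22, and acyl–oxygen reductive elimination forms C12–O and releases 23 with nickel(0) carbonyl. The closest known reactions are the nickel(0) oxidative cyclisation of alkynes with aldehydes that starts the reductive macrocyclisations of ynals, the carbonylation of such nickelacycles to butenolides, and the Mo- or Ru-carbonyl hetero-Pauson–Khand reaction of 1,6- and 1,7-ynals; the combination has not been shown for a ten-membered ring or for an enal. The ten-membered carbocycle closes in the oxidative cyclisation by C6–C7 bond formation exo to the alkyne (C7=C11 ends exocyclic), and the five-membered lactone closes last by reductive elimination at nickel. The single new stereocentre C6 is set in the oxidative cyclisation by the C8 stereocentre: allylic strain with the C13 arm should hold C8–H in the plane of the forming alkene so that the silyloxy group blocks one face of the nickelacycle, and a wrong C6 epimer can still be equilibrated through the furanolate. The step needs the aldehyde to react in preference to the C1 ketone and to the enal C=C, and exo in preference to endo closure: the ketone is flanked by quaternary C10, C4 is fully substituted so that conjugate cyclisation would build a quaternary centre in an eight-membered ring, and the endo mode would give a bridged trans-cycloundecene. C13 is carried as a silyl ether because a propargylic (then allylic) acetate would be ionised by nickel(0), and the E-alkene, quaternary C10, the linear alkyne and slow addition at high dilution favour the intramolecular path.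

Step 15
Reactants: 23 (6R,8S,10R)-10-acetoxy-8,13-bis[(tert-butyldimethylsilyl)oxy]-1-oxogermacra-4E,7(11)-dien-12,6-olide
Product: 24 (6R,8S,10R)-10-acetoxy-8,13-dihydroxy-1-oxogermacra-4E,7(11)-dien-12,6-olide
Conditions: HF·pyridine, pyridine, THF, 0 → 23 °C
Reagents that add atoms: none
Why: Buffered HF·pyridine removes both silyl ethers under non-basic conditions, which avoids furanolate formation at C6 and migration of the lactone to the C8 oxygen.

Step 16
Reactants: 24 (6R,8S,10R)-10-acetoxy-8,13-dihydroxy-1-oxogermacra-4E,7(11)-dien-12,6-olide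
Product: 25 (6R,8S,10R)-10,13-diacetoxy-8-hydroxy-1-oxogermacra-4E,7(11)-dien-12,6-olide
Conditions: AcCl (1.1 equiv), 2,4,6-collidine, CH2Cl2, −78 °C
Reagents that add atoms: acetyl chloride, CC(Cl)=O
Why: Acetyl chloride with collidine at low temperature acylates a primary hydroxyl selectively over a hindered secondary one, so only C13–OH is acetylated.

Step 17
Reactants: 25 (6R,8S,10R)-10,13-diacetoxy-8-hydroxy-1-oxogermacra-4E,7(11)-dien-12,6-olide
Product: 26 (6R,8S,10R)-10,13-diacetoxy-8-(methacryloyloxy)-1-oxogermacra-4E,7(11)-dien-12,6-olide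
Conditions: methacrylic anhydride, DMAP (cat.), i-Pr2NEt, CH2Cl2, 0 °C
Reagents that add atoms: methacrylic anhydride, C=C(C)C(=O)OC(=O)C(C)=C
Why: DMAP-catalysed acylation with the anhydride esterifies the remaining secondary C8 hydroxyl at low temperature and short base exposure, with retention at C8.

Step 18
Reactants: 26 (6R,8S,10R)-10,13-diacetoxy-8-(methacryloyloxy)-1-oxogermacra-4E,7(11)-dien-12,6-olide
Product: 27 glaucolide A, (4R,5R,6S,8S,10R)-10,13-diacetoxy-4,5-epoxy-8-(methacryloyloxy)-1-oxogermacr-7(11)-en-12,6-olide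
Conditions: mCPBA, NaHCO3, CH2Cl2, 0 °C
Reagents that add atoms: 3-chloroperoxybenzoic acid, OOC(=O)c1cccc(Cl)c1
Why: Prilezhaev epoxidation picks the only electron-rich alkene (C4=C5) over the methacrylate and butenolide alkenes and adds oxygen syn from the outer face of the E-alkene in the ten-membered ring, which, as in related germacranolides, should give the trans-epoxide with 4R,5R configuration.

**Compound list**
1 | (R)-citramalic acid | OC(=O)C[C@@](C)(O)C(O)=O | starting material
2 | 2-[(4R)-2,2,4-trimethyl-5-oxo-1,3-dioxolan-4-yl]acetic acid | OC(=O)C[C@@]1(C)OC(C)(C)OC1=O | intermediate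
3 | tert-butyldimethyl(prop-2-yn-1-yloxy)silane | C#CCO[Si](C)(C)C(C)(C)C | starting material
4 | 2-[(4R)-2,2,4-trimethyl-5-oxo-1,3-dioxolan-4-yl]acetyl chloride | ClC(=O)C[C@@]1(C)OC(C)(C)OC1=O | intermediate
5 | (5R)-5-{5-[(tert-butyldimethylsilyl)oxy]-2-oxopent-3-yn-1-yl}-2,2,5-trimethyl-1,3-dioxolan-4-one | CC(C)(C)[Si](C)(C)OCC#CC(=O)C[C@@]1(C)OC(C)(C)OC1=O | intermediate
6 | (5R)-5-{(2S)-5-[(tert-butyldimethylsilyl)oxy]-2-hydroxypent-3-yn-1-yl}-2,2,5-trimethyl-1,3-dioxolan-4-one | CC(C)(C)[Si](C)(C)OCC#C[C@@H](O)C[C@@]1(C)OC(C)(C)OC1=O | intermediate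
7 | (5R)-5-{(2S)-2,5-bis[(tert-butyldimethylsilyl)oxy]pent-3-yn-1-yl}-2,2,5-trimethyl-1,3-dioxolan-4-one | CC(C)(C)[Si](C)(C)OCC#C[C@@H](O[Si](C)(C)C(C)(C)C)C[C@@]1(C)OC(C)(C)OC1=O | intermediate
8 | (2R,4S)-4,7-bis[(tert-butyldimethylsilyl)oxy]-2-hydroxy-N-methoxy-N,2-dimethylhept-5-ynamide | CC(C)(C)[Si](C)(C)OCC#C[C@@H](O[Si](C)(C)C(C)(C)C)C[C@@](C)(O)C(=O)N(C)OC | intermediate
9 | tert-butyl(but-3-yn-1-yloxy)dimethylsilane | C#CCCO[Si](C)(C)C(C)(C)C | starting material
10 | [(E)-4-[(tert-butyldimethylsilyl)oxy]-2-methylbut-1-en-1-yl]dimethylalane | CC(C)(C)[Si](C)(C)OCC/C(C)=C/[Al](C)C | intermediate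
11 | lithium butyl[(E)-4-[(tert-butyldimethylsilyl)oxy]-2-methylbut-1-en-1-yl]dimethylalanate | CC(C)(C)[Si](C)(C)OCC/C(C)=C/[Al-](C)(C)CCCC.[Li+] | intermediate
12 | (E)-5-[(tert-butyldimethylsilyl)oxy]-3-methylpent-2-en-1-ol | CC(C)(C)[Si](C)(C)OCC/C(C)=C/CO | intermediate
13 | tert-butyl{[(E)-5-[(4-methoxybenzyl)oxy]-3-methylpent-3-en-1-yl]oxy}dimethylsilane | CC(C)(C)[Si](C)(C)OCC/C(C)=C/COCc1ccc(OC)cc1 | intermediate
14 | (E)-5-[(4-methoxybenzyl)oxy]-3-methylpent-3-en-1-ol | OCC/C(C)=C/COCc1ccc(OC)cc1 | intermediate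
15 | 1-({[(E)-5-iodo-3-methylpent-2-en-1-yl]oxy}methyl)-4-methoxybenzene | ICC/C(C)=C/COCc1ccc(OC)cc1 | intermediate
16 | [(E)-5-[(4-methoxybenzyl)oxy]-3-methylpent-3-en-1-yl]lithium | [Li]CC/C(C)=C/COCc1ccc(OC)cc1 | intermediate
17 | (2E,7R,9S)-9,12-bis[(tert-butyldimethylsilyl)oxy]-7-hydroxy-1-[(4-methoxybenzyl)oxy]-3,7-dimethyldodec-2-en-10-yn-6-one | CC(C)(C)[Si](C)(C)OCC#C[C@@H](O[Si](C)(C)C(C)(C)C)C[C@@](C)(O)C(=O)CC/C(C)=C/COCc1ccc(OC)cc1 | intermediate
18 | (2E,7R,9S)-9,12-bis[(tert-butyldimethylsilyl)oxy]-1-[(4-methoxybenzyl)oxy]-3,7-dimethyl-6-oxododec-2-en-10-yn-7-yl acetate | CC(C)(C)[Si](C)(C)OCC#C[C@@H](O[Si](C)(C)C(C)(C)C)C[C@@](C)(OC(C)=O)C(=O)CC/C(C)=C/COCc1ccc(OC)cc1 | intermediate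
19 | (2E,7R,9S)-9,12-bis[(tert-butyldimethylsilyl)oxy]-1-hydroxy-3,7-dimethyl-6-oxododec-2-en-10-yn-7-yl acetate | CC(C)(C)[Si](C)(C)OCC#C[C@@H](O[Si](C)(C)C(C)(C)C)C[C@@](C)(OC(C)=O)C(=O)CC/C(C)=C/CO | intermediate
20 | (2E,7R,9S)-9,12-bis[(tert-butyldimethylsilyl)oxy]-3,7-dimethyl-1,6-dioxododec-2-en-10-yn-7-yl acetate (acyclic ynal) | CC(C)(C)[Si](C)(C)OCC#C[C@@H](O[Si](C)(C)C(C)(C)C)C[C@@](C)(OC(C)=O)C(=O)CC/C(C)=C/C=O | intermediate
21 | PCy3-ligated oxanickelacyclopentene (Ni bound to O–C6 and to C11; ten-membered ring closed) | CC(C)(C)[Si](C)(C)O[C@H]1C[C@@](C)(OC(C)=O)C(=O)CC/C(C)=C/[C@H]2O[Ni-]([P+](C3CCCCC3)(C3CCCCC3)C3CCCCC3)C(CO[Si](C)(C)C(C)(C)C)=C12 | intermediate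
22 | PCy3-ligated acylnickel alkoxide (CO inserted between Ni and C11) | CC(C)(C)[Si](C)(C)O[C@H]1C[C@@](C)(OC(C)=O)C(=O)CC/C(C)=C/[C@H]2O[Ni-]([P+](C3CCCCC3)(C3CCCCC3)C3CCCCC3)C(=O)C(CO[Si](C)(C)C(C)(C)C)=C12 | intermediate
23 | (6R,8S,10R)-10-acetoxy-8,13-bis[(tert-butyldimethylsilyl)oxy]-1-oxogermacra-4E,7(11)-dien-12,6-olide | CC(C)(C)[Si](C)(C)O[C@H]1C[C@@](C)(OC(C)=O)C(=O)CC/C(C)=C/[C@H]2OC(=O)C(CO[Si](C)(C)C(C)(C)C)=C12 | intermediate
24 | (6R,8S,10R)-10-acetoxy-8,13-dihydroxy-1-oxogermacra-4E,7(11)-dien-12,6-olide | O[C@H]1C[C@@](C)(OC(C)=O)C(=O)CC/C(C)=C/[C@H]2OC(=O)C(CO)=C12 | intermediate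
25 | (6R,8S,10R)-10,13-diacetoxy-8-hydroxy-1-oxogermacra-4E,7(11)-dien-12,6-olide | O[C@H]1C[C@@](C)(OC(C)=O)C(=O)CC/C(C)=C/[C@H]2OC(=O)C(COC(C)=O)=C12 | intermediate
26 | (6R,8S,10R)-10,13-diacetoxy-8-(methacryloyloxy)-1-oxogermacra-4E,7(11)-dien-12,6-olide | C=C(C)C(=O)O[C@H]1C[C@@](C)(OC(C)=O)C(=O)CC/C(C)=C/[C@H]2OC(=O)C(COC(C)=O)=C12 | intermediate
27 | glaucolide A (4R,5R,6S,8S,10R) | C=C(C)C(=O)O[C@H]1C[C@@](C)(OC(C)=O)C(=O)CC[C@@]2(C)O[C@@H]2[C@H]2OC(=O)C(COC(C)=O)=C12 | target

**Step count**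
Total: 18 steps. Longest linear sequence: 14 steps (steps 1–5, then 10–18, from (R)-citramalic acid).

**Steps most likely to fail**

1. Step 14. The ten-membered ring may not close: oligomerisation, cyclisation through the enal C=C or the C1 ketone, or loss of nickel to other sites can take over, and C6 may form with the wrong configuration. The fallback uses known chemistry: a Nozaki–Hiyama–Kishi ring closure of a (Z)-β-iodo enoate that already carries C12, with the chromium alkoxide lactonising onto the ester. It sets out from acetate 18. HF·pyridine at 0 °C should remove only the primary silyl group to give propargylic alcohol F1. TEMPO/PhI(OAc)2 in aqueous MeCN should give ynoic acid F2, and TMSCHN2 its methyl ynoate F3. MgI2 with paraformaldehyde (iodo-aldol, β-iodo Morita–Baylis–Hillman type) should add iodide at C7 and the hydroxymethyl group at C11 to give iodo enoate F4, with iodine cis to the ester. TBSCl/imidazole should give silyl ether F5, DDQ allylic alcohol F6, and MnO2 enal F7. CrCl2 with catalytic NiCl2 in DMSO–THF at high dilution should then form C6–C7 and, after lactonisation, rejoin the route at 23.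

2. Step 18. The peracid may attack the wrong face, or both faces, of the 4E-alkene if the ring conformation differs from that of related germacranolides. The fallback sets out from 26. NBS in aqueous THF at 0 °C should form the bromonium ion on the same exposed face and open it with water at the tertiary C4, giving bromohydrin F8. Ag2O should then close the epoxide with inversion at C5, which places the oxygen on the face the peracid does not reach, and the route is rejoined at 27.

3. Step 10. Acyl substitution at the hindered α-oxido Weinreb amide may be slow, so that proton transfer or cyclisation–elimination of the homoallylic lithium consumes the nucleophile. The fallback replaces the organolithium addition by a palladium-catalysed Fukuyama ketone synthesis. It sets out from dioxolanone 7 and iodide 15. AlMe3/EtSH should open 7 to thioester F9, and zinc dust with LiCl in THF should convert 15 into alkylzinc iodide F10. Coupling of F9 and F10 with PdCl2(PPh3)2 in THF–toluene should give ketone 17, where the route is rejoined.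

**Further compounds**
F1 | step 14 | (2E,7R,9S)-9-[(tert-butyldimethylsilyl)oxy]-12-hydroxy-1-[(4-methoxybenzyl)oxy]-3,7-dimethyl-6-oxododec-2-en-10-yn-7-yl acetate | OCC#C[C@@H](O[Si](C)(C)C(C)(C)C)C[C@@](C)(OC(C)=O)C(=O)CC/C(C)=C/COCc1ccc(OC)cc1
F2 | step 14 | (4S,6R,10E)-6-acetoxy-4-[(tert-butyldimethylsilyl)oxy]-12-[(4-methoxybenzyl)oxy]-6,10-dimethyl-7-oxododec-10-en-2-ynoic acid | OC(=O)C#C[C@@H](O[Si](C)(C)C(C)(C)C)C[C@@](C)(OC(C)=O)C(=O)CC/C(C)=C/COCc1ccc(OC)cc1
F3 | step 14 | methyl ester of F2 (methyl ynoate) | COC(=O)C#C[C@@H](O[Si](C)(C)C(C)(C)C)C[C@@](C)(OC(C)=O)C(=O)CC/C(C)=C/COCc1ccc(OC)cc1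
F4 | step 14 | methyl (2Z,4S,6R,10E)-6-acetoxy-4-[(tert-butyldimethylsilyl)oxy]-2-(hydroxymethyl)-3-iodo-12-[(4-methoxybenzyl)oxy]-6,10-dimethyl-7-oxododeca-2,10-dienoate | COC(=O)/C(CO)=C(\I)[C@@H](O[Si](C)(C)C(C)(C)C)C[C@@](C)(OC(C)=O)C(=O)CC/C(C)=C/COCc1ccc(OC)cc1
F5 | step 14 | tert-butyldimethylsilyl ether of F4 at the hydroxymethyl group | COC(=O)/C(CO[Si](C)(C)C(C)(C)C)=C(\I)[C@@H](O[Si](C)(C)C(C)(C)C)C[C@@](C)(OC(C)=O)C(=O)CC/C(C)=C/COCc1ccc(OC)cc1
F6 | step 14 | allylic alcohol from F5 (PMB removed) | COC(=O)/C(CO[Si](C)(C)C(C)(C)C)=C(\I)[C@@H](O[Si](C)(C)C(C)(C)C)C[C@@](C)(OC(C)=O)C(=O)CC/C(C)=C/CO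
F7 | step 14 | enal from F6 (iodo enoate aldehyde for the chromium ring closure) | COC(=O)/C(CO[Si](C)(C)C(C)(C)C)=C(\I)[C@@H](O[Si](C)(C)C(C)(C)C)C[C@@](C)(OC(C)=O)C(=O)CC/C(C)=C/C=O
F8 | step 18 | 5-bromo-4-hydroxy bromohydrin of 26 (Br at C5 anti to OH at C4) | C=C(C)C(=O)O[C@H]1C[C@@](C)(OC(C)=O)C(=O)CC[C@@](C)(O)[C@@H](Br)[C@H]2OC(=O)C(COC(C)=O)=C12
F9 | step 10 | S-ethyl (2R,4S)-4,7-bis[(tert-butyldimethylsilyl)oxy]-2-hydroxy-2-methylhept-5-ynethioate | CC(C)(C)[Si](C)(C)OCC#C[C@@H](O[Si](C)(C)C(C)(C)C)C[C@@](C)(O)C(=O)SCC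
F10 | step 10 | [(E)-5-[(4-methoxybenzyl)oxy]-3-methylpent-3-en-1-yl]zinc iodide | I[Zn]CC/C(C)=C/COCc1ccc(OC)cc1
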